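In daucane numbering the cycloheptene ring (C1, C5–C10) is opened at two bonds: C1–C10, which joins the quaternary ring-fusion carbon beside the C2 ketone to the ester-bearing carbinol carbon (an aldol retron), and C7–C8, the sp3–sp2 bond of the cis C8=C9 alkene. The key step unites, in one flask, a cyclopentene whose silyl enol ether and C5 vinyl group are latent nucleophiles at C1 and C7 with (Z)-3-iodobut-2-enal, a three-carbon bis-electrophile: fluoride-triggered aldol addition with trapping of the aldolate by 4-methoxybenzoyl chloride, then hydroboration and intramolecular B-alkyl Suzuki–Miyaura coupling. This closes the seven-membered ring, sets C1 and C10 and installs the ester.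

Key step: step 8

Remark: daucane numbering is used throughout (C1 methyl-bearing ring-fusion carbon, C2 ketone, C3 CH2, C4 isopropyl-bearing CH, C5 hydroxyl-bearing ring-fusion carbon, C6 and C7 CH2, C8 methyl-bearing alkene carbon, C9 alkene CH, C10 ester-bearing CH); imide 4 is taken as purchasable.

Step 1
Reactants: 1 but-2-yn-1-ol
Product: 2 (2Z)-3-iodobut-2-en-1-ol
Conditions: NaAlH2(OCH2CH2OMe)2 (Red-Al), THF, 0 °C; then I2, −78 °C to rt
Reagents that add atoms: iodine, II
Why: Hydroxyl-directed trans-hydroalumination of the propargylic alcohol puts aluminium on C3 in a cyclic alanate, and iodinolysis with retention should give the Z iodoalkene (Red-Al reduction–iodination).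

Step 2
Reactants: 2 (2Z)-3-iodobut-2-en-1-ol
Product: 3 (2Z)-3-iodobut-2-enal
Conditions: MnO2, CH2Cl2, rt, dark
Reagents that add atoms: none
Why: Allylic oxidation with activated MnO2 stops at the aldehyde under neutral conditions and should leave the Z alkene untouched.

Step 3
Reactants: 4 (4R)-4-benzyl-3-(3-methylbutanoyl)-1,3-oxazolidin-2-one; 5 1-bromobut-2-yne
Product: 6 (4R)-4-benzyl-3-[(2R)-2-(propan-2-yl)hex-4-ynoyl]-1,3-oxazolidin-2-one
Conditions: NaN(SiMe3)2, THF, −78 °C; then 5, −78 to −40 °C
Reagents that add atoms: 1-bromobut-2-yne (5), CC#CCBr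
Why: Evans asymmetric alkylation: the chelated Z sodium enolate is attacked by the propargylic bromide on the face away from the benzyl group, which sets the (R) isopropyl-bearing centre (the later C4).

Step 4
Reactants: 6 (4R)-4-benzyl-3-[(2R)-2-(propan-2-yl)hex-4-ynoyl]-1,3-oxazolidin-2-one
Product: 7 (4R)-4-benzyl-3-[(2R)-4-oxo-2-(propan-2-yl)hexanoyl]-1,3-oxazolidin-2-one
Conditions: NaAuCl4·2H2O (5 mol %), EtOH–H2O, rt
Reagents that add atoms: water, O
Why: Carbonyl-assisted alkyne hydration: the imide carbonyl oxygen attacks the gold-activated alkyne in 5-exo-dig fashion, so the new ketone should form at the proximal alkyne carbon and give the 1,4-dicarbonyl compound.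

Step 5
Reactants: 7 (4R)-4-benzyl-3-[(2R)-4-oxo-2-(propan-2-yl)hexanoyl]-1,3-oxazolidin-2-one
Product: 8 (4R)-2-methyl-4-(propan-2-yl)cyclopentane-1,3-dione
Conditions: LiN(SiMe3)2 (2.2 equiv), THF, −78 to 0 °C; then aq. HCl
Reagents that add atoms: none
Why: Intramolecular Claisen (Dieckmann-type) acylation: the ethyl ketone enolate attacks the exocyclic imide carbonyl in a 5-exo-trig closure and expels the oxazolidinone, and immediate deprotonation of the dione should shield the isopropyl-bearing centre from epimerisation.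

Step 6
Reactants: 8 (4R)-2-methyl-4-(propan-2-yl)cyclopentane-1,3-dione
Product: 9 (5R)-3-[(tert-butyldimethylsilyl)oxy]-2-methyl-5-(propan-2-yl)cyclopent-2-en-1-one
Conditions: t-BuMe2SiCl, Et3N, CH2Cl2, 0 °C
Reagents that add atoms: tert-butyl(chloro)dimethylsilane, CC(C)(C)[Si](C)(C)Cl
Why: O-Silylation of the vinylogous acid should occur at the oxygen remote from the isopropyl-bearing carbon, the less hindered site that also avoids allylic strain, which leaves the carbonyl next to that carbon free.

Step 7
Reactants: 9 (5R)-3-[(tert-butyldimethylsilyl)oxy]-2-methyl-5-(propan-2-yl)cyclopent-2-en-1-one; 10 vinylmagnesium bromide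
Product: 12 tert-butyl({(3S,4R)-3-ethenyl-2-methyl-4-(propan-2-yl)-3-[(triethylsilyl)oxy]cyclopent-1-en-1-yl}oxy)dimethylsilane, via bromomagnesium tertiary alkoxide 11 (not isolated)
Conditions: CH2=CHMgBr, CeCl3, THF, −78 °C; then Et3SiOTf, Et3N, −78 to 0 °C
Reagents that add atoms: vinylmagnesium bromide (10), C=C[Mg]Br; triethylsilyl trifluoromethanesulfonate, CC[Si](CC)(CC)OS(=O)(=O)C(F)(F)F
Why: Stork–Danheiser-type 1,2-addition of the organocerium reagent to the vinylogous ester carbonyl anti to the neighbouring isopropyl group sets C5 with oxygen cis to isopropyl, and silylation of the alkoxide in the flask keeps the acid-labile tertiary allylic carbinol from ionising.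

Step 8
Reactants: 12 tert-butyl({(3S,4R)-3-ethenyl-2-methyl-4-(propan-2-yl)-3-[(triethylsilyl)oxy]cyclopent-1-en-1-yl}oxy)dimethylsilane; 3 (2Z)-3-iodobut-2-enal; 13 4-methoxybenzoyl chloride
Product: 17 (3R,3aS,8R,8aR)-6,8a-dimethyl-1-oxo-3-(propan-2-yl)-3a-[(triethylsilyl)oxy]-1,2,3,3a,4,5,8,8a-octahydroazulen-8-yl 4-methoxybenzoate, via sulfonium aldolate 14 (not isolated), via acyclic iodoalkenyl anisoate 15 (not isolated), via B-alkyl-9-BBN 16 (not isolated)
Conditions: 3, (Me2N)3S+ Me3SiF2− (TASF), THF, −78 °C; then 13, −78 to 0 °C; then 9-BBN, THF, 0 °C to rt; then Pd(dppf)Cl2 (10 mol %), AsPh3, aq. Cs2CO3, DMF, rt, 5 mM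
Reagents that add atoms: (2Z)-3-iodobut-2-enal (3), C/C(I)=C/C=O; 4-methoxybenzoyl chloride (13), COc1ccc(C(=O)Cl)cc1
Why: Fluoride removes the tert-butyldimethylsilyl group of 12 and the metal-free C1 enolate adds to the aldehyde carbon of 3 through an open transition state (fluoride-mediated Mukaiyama-type aldol addition), which forms C1–C10; acylation of the aldolate by 13 stops retro-aldol cleavage and masks the alkoxide before the borane is added. 9-BBN then hydroborates the vinyl group at its terminal carbon C7, and zerovalent palladium inserts into the C8–I bond, takes over the primary alkyl group from boron and forms C7–C8 by reductive elimination with retention of the Z geometry (intramolecular B-alkyl Suzuki–Miyaura coupling). The cycloheptene ring is thereby closed by C(sp3)–C(sp2) coupling through an eight-membered palladacycle, a closure open only to the cis ring alkene that the Z iodide provides. C1 is controlled by the substrate: the aldehyde should attack the enolate face anti to the pseudo-axial silyloxy group on C5 and to the isopropyl group on C4, so the new chain is cis to the two-carbon arm and the methyl group ends up cis to the C5 oxygen, as the cis ring fusion needs. C10 is controlled by simple diastereoselection in the open transition state, in which the two oxygen atoms are anti and the iodoalkenyl group lies beside the C1 methyl group and not beside the fully substituted C5, which should give the (R)-carbinol. The step needs 1,2-addition to the enal (its β-carbon is disubstituted and hindered), hydroboration of the monosubstituted alkene faster than reduction of the neopentylic ketone, oxidative addition at C–I faster than ionisation of the hindered allylic ester, and high dilution to favour ring closure.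

Step 9
Reactants: 17 (3R,3aS,8R,8aR)-6,8a-dimethyl-1-oxo-3-(propan-2-yl)-3a-[(triethylsilyl)oxy]-1,2,3,3a,4,5,8,8a-octahydroazulen-8-yl 4-methoxybenzoate
Product: 18 (3R,3aS,8R,8aR)-3a-hydroxy-6,8a-dimethyl-1-oxo-3-(propan-2-yl)-1,2,3,3a,4,5,8,8a-octahydroazulen-8-yl 4-methoxybenzoate
Conditions: HF·pyridine, pyridine–THF, 0 °C to rt
Reagents that add atoms: none
Why: Fluoride cleaves the tertiary triethylsilyl ether (desilylation), and the allylic ester, the ketone and the liberated tertiary alcohol should be inert to buffered HF·pyridine.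

Compound list
1 | but-2-yn-1-ol | CC#CCO | starting material
2 | (2Z)-3-iodobut-2-en-1-ol | C/C(I)=C/CO | intermediate
3 | (2Z)-3-iodobut-2-enal | C/C(I)=C/C=O | intermediate
4 | (4R)-4-benzyl-3-(3-methylbutanoyl)-1,3-oxazolidin-2-one | CC(C)CC(=O)N1[C@H](Cc2ccccc2)COC1=O | starting material
5 | 1-bromobut-2-yne | CC#CCBr | starting material
6 | (4R)-4-benzyl-3-[(2R)-2-(propan-2-yl)hex-4-ynoyl]-1,3-oxazolidin-2-one | CC#CC[C@H](C(C)C)C(=O)N1[C@H](Cc2ccccc2)COC1=O | intermediate
7 | (4R)-4-benzyl-3-[(2R)-4-oxo-2-(propan-2-yl)hexanoyl]-1,3-oxazolidin-2-one | CCC(=O)C[C@H](C(C)C)C(=O)N1[C@H](Cc2ccccc2)COC1=O | intermediate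
8 | (4R)-2-methyl-4-(propan-2-yl)cyclopentane-1,3-dione (C2 undefined, enolised) | CC1C(=O)C[C@H](C(C)C)C1=O | intermediate
9 | (5R)-3-[(tert-butyldimethylsilyl)oxy]-2-methyl-5-(propan-2-yl)cyclopent-2-en-1-one | CC1=C(O[Si](C)(C)C(C)(C)C)C[C@H](C(C)C)C1=O | intermediate
10 | vinylmagnesium bromide | C=C[Mg]Br | starting material
11 | bromomagnesium (1S,5R)-3-[(tert-butyldimethylsilyl)oxy]-1-ethenyl-2-methyl-5-(propan-2-yl)cyclopent-2-en-1-olate (vinyl trans to isopropyl) | C=C[C@]1(O[Mg]Br)[C@@H](C(C)C)CC(O[Si](C)(C)C(C)(C)C)=C1C | intermediate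
12 | tert-butyl({(3S,4R)-3-ethenyl-2-methyl-4-(propan-2-yl)-3-[(triethylsilyl)oxy]cyclopent-1-en-1-yl}oxy)dimethylsilane (silyloxy cis to isopropyl) | C=C[C@]1(O[Si](CC)(CC)CC)[C@@H](C(C)C)CC(O[Si](C)(C)C(C)(C)C)=C1C | intermediate
13 | 4-methoxybenzoyl chloride | COc1ccc(C(=O)Cl)cc1 | starting material
14 | tris(dimethylamino)sulfonium (1R,2Z)-1-{(1R,2S,3R)-2-ethenyl-1-methyl-5-oxo-3-(propan-2-yl)-2-[(triethylsilyl)oxy]cyclopentyl}-3-iodobut-2-en-1-olate | CN(C)[S+](N(C)C)N(C)C.[O-][C@H](/C=C(/C)I)[C@@]1(C)C(=O)C[C@H](C(C)C)[C@]1(C=C)O[Si](CC)(CC)CC | intermediate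
15 | (1R,2Z)-1-{(1R,2S,3R)-2-ethenyl-1-methyl-5-oxo-3-(propan-2-yl)-2-[(triethylsilyl)oxy]cyclopentyl}-3-iodobut-2-en-1-yl 4-methoxybenzoate | COc1ccc(cc1)C(=O)O[C@H](/C=C(/C)I)[C@@]1(C)C(=O)C[C@H](C(C)C)[C@]1(C=C)O[Si](CC)(CC)CC | intermediate
16 | (1R,2Z)-1-{(1R,2S,3R)-2-[2-(9-borabicyclo[3.3.1]nonan-9-yl)ethyl]-1-methyl-5-oxo-3-(propan-2-yl)-2-[(triethylsilyl)oxy]cyclopentyl}-3-iodobut-2-en-1-yl 4-methoxybenzoate | COc1ccc(cc1)C(=O)O[C@H](/C=C(/C)I)[C@@]1(C)C(=O)C[C@H](C(C)C)[C@]1(CCB2C3CCCC2CCC3)O[Si](CC)(CC)CC | intermediate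
17 | (3R,3aS,8R,8aR)-6,8a-dimethyl-1-oxo-3-(propan-2-yl)-3a-[(triethylsilyl)oxy]-1,2,3,3a,4,5,8,8a-octahydroazulen-8-yl 4-methoxybenzoate | COc1ccc(C(=O)O[C@@H]2C=C(C)CC[C@]3(O[Si](CC)(CC)CC)[C@@H](C(C)C)CC(=O)[C@]23C)cc1 | intermediate
18 | (3R,3aS,8R,8aR)-3a-hydroxy-6,8a-dimethyl-1-oxo-3-(propan-2-yl)-1,2,3,3a,4,5,8,8a-octahydroazulen-8-yl 4-methoxybenzoate | COc1ccc(C(=O)O[C@@H]2C=C(C)CC[C@]3(O)[C@@H](C(C)C)CC(=O)[C@]23C)cc1 | target

Total step count: 9. Longest linear sequence: 7 steps (steps 3 to 9, from imide 4).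

Steps most likely to fail

Step 8. Several processes could defeat the one-flask sequence:
- aldol addition on the wrong enolate face or with the opposite relative topicity, which would give diastereomers at C1 or C10;
- β-elimination of the silyloxy group from the free enolate;
- reduction of the ketone by 9-BBN in competition with hydroboration;
- oligomerisation or protodeboronation outrunning the seven-membered ring closure.

The fallback sets out from 9 and comes back at 17, and closes the ring by metathesis instead of cross-coupling. CeCl3-mediated addition of 3-methylbut-3-en-1-ylmagnesium bromide to 9 and trapping with Et3SiOTf would give the homologous bis-silyl ether F1. Its fluoride-triggered aldol addition to (E)-but-2-enal, with acylation of the aldolate by 13, would give the acyclic diene ester F2. Ring-closing metathesis of F2 with the second-generation Hoveyda–Grubbs catalyst (toluene, 80 °C) would form the C8=C9 alkene with loss of propene and deliver 17.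

Step 7. The basic vinyl reagent may deprotonate the carbon α to the carbonyl (loss of the C4 configuration), add in conjugate fashion with expulsion of the silyloxy group, or the tertiary allylic alkoxide may ionise to the dienone during silylation.

The fallback sets out from 9 and comes back at 12. Addition of the smaller and far less basic ethynylmagnesium bromide (CeCl3, THF, −78 °C) with Et3SiOTf trapping would give the ethynyl carbinol silyl ether F3. Semi-hydrogenation of F3 (H2, Pd/CaCO3 poisoned with Pb(OAc)2, quinoline) would give 12.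

Step 5. Enolisation may occur on the wrong side of the ketone, the enolate may fail to attack the hindered exocyclic carbonyl, or the isopropyl-bearing centre may epimerise before ring closure.

The fallback sets out from 7 and comes back at 8. Cleavage of the auxiliary (LiOH, H2O2, THF–H2O, 0 °C) would give the keto acid F4. Dehydrative cyclisation (Ac2O, NaOAc, heat) would give the enol lactone F5. The known base-induced acyl-lactone rearrangement (NaOMe, MeOH, then acid) would convert F5 into 8.

Further compounds
F1 | step 8 | tert-butyl({(3S,4R)-2-methyl-3-(3-methylbut-3-en-1-yl)-4-(propan-2-yl)-3-[(triethylsilyl)oxy]cyclopent-1-en-1-yl}oxy)dimethylsilane | C=C(C)CC[C@]1(O[Si](CC)(CC)CC)[C@@H](C(C)C)CC(O[Si](C)(C)C(C)(C)C)=C1C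
F2 | step 8 | (1R,2E)-1-{(1R,2S,3R)-1-methyl-2-(3-methylbut-3-en-1-yl)-5-oxo-3-(propan-2-yl)-2-[(triethylsilyl)oxy]cyclopentyl}but-2-en-1-yl 4-methoxybenzoate | COc1ccc(cc1)C(=O)O[C@H](/C=C/C)[C@@]1(C)C(=O)C[C@H](C(C)C)[C@]1(CCC(C)=C)O[Si](CC)(CC)CC
F3 | step 7 | tert-butyl({(3R,4R)-3-ethynyl-2-methyl-4-(propan-2-yl)-3-[(triethylsilyl)oxy]cyclopent-1-en-1-yl}oxy)dimethylsilane (same spatial arrangement as 12) | C#C[C@]1(O[Si](CC)(CC)CC)[C@@H](C(C)C)CC(O[Si](C)(C)C(C)(C)C)=C1C
F4 | step 5 | (2R)-4-oxo-2-(propan-2-yl)hexanoic acid | CCC(=O)C[C@H](C(C)C)C(=O)O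
F5 | step 5 | (3R)-5-ethylidene-3-(propan-2-yl)oxolan-2-one | CC=C1C[C@H](C(C)C)C(=O)O1
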